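**Plan**

- Retrosynthetic cuts, in order: the S–O bond of the sulfate; C16–C(butenolide) (B-alkyl Suzuki); C15=C16 (Wittig on a lactol); the C13a–O bond of a γ-lactone (Baeyer–Villiger oxygen insertion into a cyclobutanone); the two cyclobutanone bonds made by a ketene [2+2]; C13=CH2 (Wittig); C1=C10 (McMurry); C9–C11 and C9–CH3 (enolate alkylations); C3–C4 (conjugate addition to pulegone).
- Forward: ring B is the pulegone ring; ring A is closed by McMurry coupling; the side chain is grown to a but-3-enyl group and converted into a 3-substituted cyclobutanone; this is expanded to the γ-lactone, opened (lactol, Wittig), coupled with the bromobutenolide and sulfated last.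
- Feature used: C13 carries two almost identical alkyl arms plus CH2O. C13, C13a, C14 and C15 map onto a 3-substituted cyclobutanone (C13a and C14 its two CH2 groups, C15 its C=O), and the two CH2 groups become different only when oxygen is inserted next to one of them.
- Stereochemistry: C8 from (S)-pulegone; C5 by base equilibration to the trans-diequatorial ketone; C9 by axial allylation of the conformationally locked enolate; C13 by catalyst-controlled choice between the enantiotopic CH2 groups.

Key step: step 11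

Remark on numbering: halimane numbering is used for positions (C1 alkene CH, C4 CMe2, C5 ring-fusion CH, C8 CHCH3, C9 quaternary C, C10 ring-fusion alkene C, C11–C12 link, C13 side-chain CH, C13a its CH2O, C14–C16 chain to the butenolide). Dec = (1S,2S,4aR)-1,2,5,5-tetramethyl-1,2,3,4,4a,5,6,7-octahydronaphthalen-1-yl, the decalin joined through C9.

Assumption: the target is drawn as the neutral hydrogen sulfate, so the last step ends with proton exchange of the pyridinium sulfate on an H+ resin; for storage the sodium salt would be preferred.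

**Step 1**
Reactants: 1 (S)-(−)-pulegone; 2 2-(2-bromoethyl)-1,3-dioxolane
Product: 4 (2R,5S)-2-[4-(1,3-dioxolan-2-yl)-2-methylbutan-2-yl]-5-methylcyclohexan-1-one, via [2-(1,3-dioxolan-2-yl)ethyl]magnesium bromide 3 (not isolated)
Conditions: 2, Mg, THF, 25 °C; CuBr·SMe2 (15 mol%), then 1, THF, −40 → 0 °C; aq. NH4Cl; NaOMe (cat.), MeOH, 23 °C; chromatography
Reagents that add atoms: none
Why: Copper-catalysed conjugate addition of the acetal Grignard reagent to the β,β-disubstituted enone builds the quaternary C4 with the C3–C1 chain, and methoxide equilibration of the epimerisable C5 should favour the trans-diequatorial (5R,8S) ketone, as for 8-substituted menthones, the minor cis epimer being removed by chromatography; C8 is the pulegone stereocentre.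

**Step 2**
Reactants: 4 (2R,5S)-2-[4-(1,3-dioxolan-2-yl)-2-methylbutan-2-yl]-5-methylcyclohexan-1-one
Product: 6 (2R,3S,6R)-6-[4-(1,3-dioxolan-2-yl)-2-methylbutan-2-yl]-2,3-dimethylcyclohexan-1-one (C2 epimer mixture), via lithium (3S,6R)-6-[4-(1,3-dioxolan-2-yl)-2-methylbutan-2-yl]-3-methylcyclohex-1-en-1-olate 5 (not isolated)
Conditions: LDA (1.1 equiv), THF, −78 °C; MeI, −78 → −40 °C
Reagents that add atoms: iodomethane, CI
Why: Kinetic deprotonation with LDA should take a proton from the unhindered C9 methylene and not the C5–H beside the quaternary C4, and the lithium enolate is C-methylated (enolate alkylation); the C9 configuration formed here is erased in step 3 and C5 is not enolised.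

**Step 3**
Reactants: 6 (2R,3S,6R)-6-[4-(1,3-dioxolan-2-yl)-2-methylbutan-2-yl]-2,3-dimethylcyclohexan-1-one
Product: 8 (2S,3S,6R)-6-[4-(1,3-dioxolan-2-yl)-2-methylbutan-2-yl]-2,3-dimethyl-2-(prop-2-en-1-yl)cyclohexan-1-one, via lithium (3S,6R)-6-[4-(1,3-dioxolan-2-yl)-2-methylbutan-2-yl]-2,3-dimethylcyclohex-1-en-1-olate 7 (not isolated)
Conditions: LDA (1.2 equiv), THF, −78 → 0 °C; DMPU, allyl bromide, −78 → 0 °C
Reagents that add atoms: allyl bromide, C=CCBr
Why: LDA should remove the C9–H (the C5–H is buried beside the quaternary C4) to give the tetrasubstituted enolate 7, whose half-chair is locked with the C5 tert-alkyl group and the C8 methyl pseudo-equatorial, so that allyl bromide adds along the stereoelectronically favoured axial line anti to the pseudo-axial C8–H, on the α-face cis to the C8 methyl, leaving the C9 methyl β (9S) (enolate C-allylation forming a quaternary centre).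

**Step 4**
Reactants: 8 (2S,3S,6R)-6-[4-(1,3-dioxolan-2-yl)-2-methylbutan-2-yl]-2,3-dimethyl-2-(prop-2-en-1-yl)cyclohexan-1-one
Product: 9 4-[(1R,3S,4S)-3,4-dimethyl-2-oxo-3-(prop-2-en-1-yl)cyclohexyl]-4-methylpentanal
Conditions: 1 M aq. HCl, THF, 23 °C
Reagents that add atoms: water, O
Why: Acid hydrolysis of the dioxolane frees the C1 aldehyde, and at room temperature the doubly α-branched ketone should not enolise appreciably, so the C5 configuration is kept.

**Step 5**
Reactants: 9 4-[(1R,3S,4S)-3,4-dimethyl-2-oxo-3-(prop-2-en-1-yl)cyclohexyl]-4-methylpentanal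
Product: 10 (1S,2S,4aR)-1,2,5,5-tetramethyl-1-(prop-2-en-1-yl)-1,2,3,4,4a,5,6,7-octahydronaphthalene
Conditions: TiCl3(DME)1.5, Zn–Cu, DME, reflux; slow addition of 9 (high dilution)
Reagents that add atoms: none
Why: Low-valent titanium couples the aldehyde and the ketone intramolecularly (McMurry keto-aldehyde cyclisation) through a titanium pinacolate that is deoxygenated in refluxing DME, which closes the six-membered ring A and fixes the double bond at C1=C10 without regiochemical ambiguity, while the vinyl group and the three stereocentres are not engaged.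

**Step 6**
Reactants: 10 (1S,2S,4aR)-1,2,5,5-tetramethyl-1-(prop-2-en-1-yl)-1,2,3,4,4a,5,6,7-octahydronaphthalene
Product: 12 3-(Dec)propan-1-ol, via 9-[3-(Dec)propyl]-9-borabicyclo[3.3.1]nonane 11 (not isolated)
Conditions: 9-BBN, THF, 0 → 23 °C; 3 M NaOH, 30% H2O2, 0 → 23 °C
Reagents that add atoms: hydrogen peroxide, OO
Why: 9-BBN adds anti-Markovnikov to the unhindered monosubstituted alkene and should ignore the trisubstituted C1=C10 alkene shielded by C9 and C5, and alkaline peroxide converts the C–B bond into the primary alcohol (hydroboration–oxidation).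

**Step 7**
Reactants: 12 3-(Dec)propan-1-ol
Product: 13 3-(Dec)propanal
Conditions: Dess–Martin periodinane, CH2Cl2, 0 → 23 °C
Reagents that add atoms: none
Why: Dess–Martin oxidation stops at the aldehyde under near-neutral conditions and leaves the alkene and the stereocentres alone.

**Step 8**
Reactants: 13 3-(Dec)propanal
Product: 14 (1S,2S,4aR)-1-(but-3-en-1-yl)-1,2,5,5-tetramethyl-1,2,3,4,4a,5,6,7-octahydronaphthalene
Conditions: Ph3PCH3Br, KOtBu, THF, 0 → 23 °C
Reagents that add atoms: methyltriphenylphosphonium bromide, C[P+](c1ccccc1)(c1ccccc1)c1ccccc1.[Br-]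
Why: Wittig methylenation of the unhindered aldehyde with the non-stabilised ylide adds the one carbon needed to place the terminal alkene at C13.

**Step 9**
Reactants: 14 (1S,2S,4aR)-1-(but-3-en-1-yl)-1,2,5,5-tetramethyl-1,2,3,4,4a,5,6,7-octahydronaphthalene; 15 trichloroacetyl chloride
Product: 17 2,2-dichloro-3-[2-(Dec)ethyl]cyclobutan-1-one (both C3 epimers), via dichloroketene 16 (not isolated)
Conditions: Zn–Cu, Et2O/DME, 23 °C, slow addition of 15 (1.5 equiv)
Reagents that add atoms: none
Why: Dichloroketene, made in the flask by zinc dechlorination of 15, undergoes thermal [2+2] cycloaddition with the monosubstituted alkene, its carbonyl carbon bonding to the terminal CH2, whereas addition to C1=C10 would have to set a quaternary C10 between the quaternary C9 and the C4-flanked C5 and should not compete; the new ring carbon forms as both epimers, which converge in step 10.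

**Step 10**
Reactants: 17 2,2-dichloro-3-[2-(Dec)ethyl]cyclobutan-1-one
Product: 18 3-[2-(Dec)ethyl]cyclobutan-1-one
Conditions: Zn dust, AcOH, 23 °C
Reagents that add atoms: none
Why: Zinc in acetic acid reduces both α-C–Cl bonds through zinc enolates (reductive dechlorination of an α,α-dichloroketone), which makes the two ring CH2 groups equivalent, so C13 is prochiral again and the epimer mixture becomes one compound.

**Step 11**
Reactants: 18 3-[2-(Dec)ethyl]cyclobutan-1-one
Product: 19 (4R)-4-[2-(Dec)ethyl]oxolan-2-one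
Conditions: (S)-3,3′-di(pyren-1-yl)-H8-BINOL hydrogen phosphate (10 mol%), 30% aq. H2O2 (1.5 equiv), CHCl3, −40 °C
Reagents that add atoms: hydrogen peroxide, OO
Why: Hydrogen peroxide, activated by hydrogen bonding to the chiral phosphoric acid, adds to the strained ketone to give a catalyst-bound Criegee adduct, and the ring CH2 antiperiplanar to the O–O bond migrates from C15 to oxygen with loss of water; the closest known reaction type is the catalytic asymmetric Baeyer–Villiger desymmetrisation of 3-substituted cyclobutanones with aqueous H2O2. The γ-lactone arises by ring expansion (1,2-shift of a ring carbon to oxygen, four- to five-membered), not by a new cyclisation, and this shift forms the C13a–O bond. C13 is not touched but becomes stereogenic: the phosphate holds the Criegee hydroxyl and the peroxide in a two-point contact, its 3,3′-aryl walls force the 3-substituent to one side, and only the pro-R CH2 of C13 should reach the antiperiplanar position, which gives 4R. The step needs enantiotopic-group selection, which only the catalyst can supply because the decalin stereocentres are too remote, and chemoselectivity over C1=C10, secured because H2O2 under Brønsted-acid catalysis is a nucleophilic oxidant that a strained ketone accepts at −40 °C while an isolated alkene is inert to it. The sense of induction is to be confirmed beforehand on 3-(2-cyclohexylethyl)cyclobutanone, and the antipodal acid is used if it proves opposite.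

**Step 12**
Reactants: 19 (4R)-4-[2-(Dec)ethyl]oxolan-2-one
Product: 20 (4R)-4-[2-(Dec)ethyl]oxolan-2-ol (anomer mixture)
Conditions: DIBAL-H (1.1 equiv), CH2Cl2, −78 °C; aq. Rochelle salt
Reagents that add atoms: none
Why: At −78 °C DIBAL-H stops at the tetrahedral aluminium hemiacetal, which gives the lactol on work-up (partial reduction of a γ-lactone); C13 is untouched.

**Step 13**
Reactants: 20 (4R)-4-[2-(Dec)ethyl]oxolan-2-ol
Product: 21 (2R)-2-[2-(Dec)ethyl]pent-4-en-1-ol
Conditions: Ph3PCH3Br (3 equiv), KOtBu (3 equiv), THF, 0 → 50 °C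
Reagents that add atoms: methyltriphenylphosphonium bromide, C[P+](c1ccccc1)(c1ccccc1)c1ccccc1.[Br-]
Why: The lactol equilibrates with its open hydroxy-aldehyde, which undergoes Wittig methylenation to add C16 and free the C13a alcohol; C13 is β to the aldehyde and cannot epimerise.

**Step 14**
Reactants: 21 (2R)-2-[2-(Dec)ethyl]pent-4-en-1-ol
Product: 22 tert-butyl(dimethyl){[(2R)-2-[2-(Dec)ethyl]pent-4-en-1-yl]oxy}silane
Conditions: TBSCl, imidazole, DMF, 23 °C
Reagents that add atoms: tert-butyldimethylsilyl chloride, CC(C)(C)[Si](C)(C)Cl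
Why: Standard silylation of the primary alcohol, so that the hydroxyl neither consumes borane nor interferes with the coupling in step 15.

**Step 15**
Reactants: 22 tert-butyl(dimethyl){[(2R)-2-[2-(Dec)ethyl]pent-4-en-1-yl]oxy}silane; 23 4-bromofuran-2(5H)-one
Product: 25 4-[(4S)-5-{[tert-butyl(dimethyl)silyl]oxy}-4-[2-(Dec)ethyl]pentyl]furan-2(5H)-one, via 9-[(4S)-5-{[tert-butyl(dimethyl)silyl]oxy}-4-[2-(Dec)ethyl]pentyl]-9-borabicyclo[3.3.1]nonane 24 (not isolated)
Conditions: 9-BBN, THF, 23 °C; then 23, PdCl2(dppf) (5 mol%), AsPh3 (10 mol%), 3 M aq. K3PO4, DMF, 23 → 40 °C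
Reagents that add atoms: none
Why: 9-BBN hydroborates only the monosubstituted alkene at C16, and the B-alkyl borane undergoes sp3–sp2 Suzuki–Miyaura coupling with the vinylogous acyl bromide 23, which adds readily to Pd(0), while the mild phosphate base should spare the butenolide.

**Step 16**
Reactants: 25 4-[(4S)-5-{[tert-butyl(dimethyl)silyl]oxy}-4-[2-(Dec)ethyl]pentyl]furan-2(5H)-one
Product: 26 4-[(4S)-5-hydroxy-4-[2-(Dec)ethyl]pentyl]furan-2(5H)-one
Conditions: HF·pyridine, THF/pyridine, 0 → 23 °C
Reagents that add atoms: none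
Why: Fluoride cleaves the primary TBS ether under buffered, weakly acidic conditions that leave the base-sensitive butenolide and the alkene untouched.

**Step 17**
Reactants: 26 4-[(4S)-5-hydroxy-4-[2-(Dec)ethyl]pentyl]furan-2(5H)-one
Product: 27 (2S)-2-[2-(Dec)ethyl]-5-(5-oxo-2,5-dihydrofuran-3-yl)pentyl hydrogen sulfate
Conditions: SO3·pyridine (3 equiv), pyridine, 23 °C; then Dowex 50W (H+ form), MeOH/H2O, 0 °C
Reagents that add atoms: sulfur trioxide–pyridine complex, [O-]S(=O)(=O)[n+]1ccccc1
Why: O-sulfation of the primary alcohol with the sulfur trioxide–pyridine complex, followed by proton exchange of the pyridinium salt, should give the hydrogen sulfate without touching the butenolide or the alkene.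

**Compound list**

1 | (S)-(−)-pulegone, (5S)-5-methyl-2-(propan-2-ylidene)cyclohexan-1-one | C[C@H]1CCC(=C(C)C)C(=O)C1 | starting material
2 | 2-(2-bromoethyl)-1,3-dioxolane | BrCCC1OCCO1 | starting material
3 | [2-(1,3-dioxolan-2-yl)ethyl]magnesium bromide | Br[Mg]CCC1OCCO1 | intermediate (not isolated)
4 | (2R,5S)-2-[4-(1,3-dioxolan-2-yl)-2-methylbutan-2-yl]-5-methylcyclohexan-1-one | C[C@H]1CC[C@H](C(C)(C)CCC2OCCO2)C(=O)C1 | intermediate
5 | lithium (3S,6R)-6-[4-(1,3-dioxolan-2-yl)-2-methylbutan-2-yl]-3-methylcyclohex-1-en-1-olate | C[C@H]1CC[C@H](C(C)(C)CCC2OCCO2)C(O[Li])=C1 | intermediate (not isolated)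
6 | (2R,3S,6R)-6-[4-(1,3-dioxolan-2-yl)-2-methylbutan-2-yl]-2,3-dimethylcyclohexan-1-one (used as the C2 epimer mixture; the all-equatorial epimer is written) | C[C@H]1CC[C@H](C(C)(C)CCC2OCCO2)C(=O)[C@@H]1C | intermediate
7 | lithium (3S,6R)-6-[4-(1,3-dioxolan-2-yl)-2-methylbutan-2-yl]-2,3-dimethylcyclohex-1-en-1-olate | C[C@H]1CC[C@H](C(C)(C)CCC2OCCO2)C(O[Li])=C1C | intermediate (not isolated)
8 | (2S,3S,6R)-6-[4-(1,3-dioxolan-2-yl)-2-methylbutan-2-yl]-2,3-dimethyl-2-(prop-2-en-1-yl)cyclohexan-1-one | C[C@H]1CC[C@H](C(C)(C)CCC2OCCO2)C(=O)[C@@]1(C)CC=C | intermediate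
9 | 4-[(1R,3S,4S)-3,4-dimethyl-2-oxo-3-(prop-2-en-1-yl)cyclohexyl]-4-methylpentanal | C[C@H]1CC[C@H](C(C)(C)CCC=O)C(=O)[C@@]1(C)CC=C | intermediate
10 | (1S,2S,4aR)-1,2,5,5-tetramethyl-1-(prop-2-en-1-yl)-1,2,3,4,4a,5,6,7-octahydronaphthalene | C[C@H]1CC[C@H]2C(=CCCC2(C)C)[C@@]1(C)CC=C | intermediate
11 | 9-[3-(Dec)propyl]-9-borabicyclo[3.3.1]nonane | C[C@H]1CC[C@H]2C(=CCCC2(C)C)[C@@]1(C)CCCB1C2CCCC1CCC2 | intermediate (not isolated)
12 | 3-(Dec)propan-1-ol | C[C@H]1CC[C@H]2C(=CCCC2(C)C)[C@@]1(C)CCCO | intermediate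
13 | 3-(Dec)propanal | C[C@H]1CC[C@H]2C(=CCCC2(C)C)[C@@]1(C)CCC=O | intermediate
14 | (1S,2S,4aR)-1-(but-3-en-1-yl)-1,2,5,5-tetramethyl-1,2,3,4,4a,5,6,7-octahydronaphthalene | C[C@H]1CC[C@H]2C(=CCCC2(C)C)[C@@]1(C)CCC=C | intermediate
15 | trichloroacetyl chloride | O=C(Cl)C(Cl)(Cl)Cl | starting material
16 | dichloroketene | O=C=C(Cl)Cl | intermediate (not isolated)
17 | 2,2-dichloro-3-[2-(Dec)ethyl]cyclobutan-1-one (both C3 epimers) | C[C@H]1CC[C@H]2C(=CCCC2(C)C)[C@@]1(C)CCC1CC(=O)C1(Cl)Cl | intermediate
18 | 3-[2-(Dec)ethyl]cyclobutan-1-one | C[C@H]1CC[C@H]2C(=CCCC2(C)C)[C@@]1(C)CCC1CC(=O)C1 | intermediate (key-step precursor)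
19 | (4R)-4-[2-(Dec)ethyl]oxolan-2-one | C[C@H]1CC[C@H]2C(=CCCC2(C)C)[C@@]1(C)CC[C@H]1COC(=O)C1 | intermediate (key-step product)
20 | (4R)-4-[2-(Dec)ethyl]oxolan-2-ol (anomer mixture) | C[C@H]1CC[C@H]2C(=CCCC2(C)C)[C@@]1(C)CC[C@H]1COC(O)C1 | intermediate
21 | (2R)-2-[2-(Dec)ethyl]pent-4-en-1-ol | C[C@H]1CC[C@H]2C(=CCCC2(C)C)[C@@]1(C)CC[C@H](CC=C)CO | intermediate
22 | tert-butyl(dimethyl){[(2R)-2-[2-(Dec)ethyl]pent-4-en-1-yl]oxy}silane | C[C@H]1CC[C@H]2C(=CCCC2(C)C)[C@@]1(C)CC[C@H](CC=C)CO[Si](C)(C)C(C)(C)C | intermediate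
23 | 4-bromofuran-2(5H)-one | O=C1C=C(Br)CO1 | starting material
24 | 9-[(4S)-5-{[tert-butyl(dimethyl)silyl]oxy}-4-[2-(Dec)ethyl]pentyl]-9-borabicyclo[3.3.1]nonane | C[C@H]1CC[C@H]2C(=CCCC2(C)C)[C@@]1(C)CC[C@H](CCCB1C2CCCC1CCC2)CO[Si](C)(C)C(C)(C)C | intermediate (not isolated)
25 | 4-[(4S)-5-{[tert-butyl(dimethyl)silyl]oxy}-4-[2-(Dec)ethyl]pentyl]furan-2(5H)-one | C[C@H]1CC[C@H]2C(=CCCC2(C)C)[C@@]1(C)CC[C@H](CCCC1=CC(=O)OC1)CO[Si](C)(C)C(C)(C)C | intermediate
26 | 4-[(4S)-5-hydroxy-4-[2-(Dec)ethyl]pentyl]furan-2(5H)-one | C[C@H]1CC[C@H]2C(=CCCC2(C)C)[C@@]1(C)CC[C@H](CCCC1=CC(=O)OC1)CO | intermediate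
27 | (2S)-2-[2-(Dec)ethyl]-5-(5-oxo-2,5-dihydrofuran-3-yl)pentyl hydrogen sulfate | C[C@H]1CC[C@H]2C(=CCCC2(C)C)[C@@]1(C)CC[C@H](CCCC1=CC(=O)OC1)COS(=O)(=O)O | target

**Step count and risks**

Total step count: 17. Longest linear sequence: 17 steps (1 → 27); 2, 15 and 23 are bought and used directly.

The three steps most likely to fail:

1. Step 11 (key step). What may go wrong: incomplete discrimination between the two enantiotopic CH2 groups, because the 3-substituent is a flexible primary alkyl chain that offers the catalyst little to hold. The lactone would then form as a mixture of C13 epimers that is hard to separate, since the other stereocentres are remote. Fallback (auxiliary control in place of catalyst control; it replaces steps 9–13): setting out from 14, hydroboration with 9-BBN gives 9-[4-(Dec)butyl]-9-borabicyclo[3.3.1]nonane F1, which is oxidised in the same flask (NaOH, H2O2) to 4-(Dec)butan-1-ol F2. TEMPO/PhI(OAc)2 in aqueous MeCN oxidises this to 4-(Dec)butanoic acid F3. Pivaloyl chloride/Et3N converts the acid into 4-(Dec)butanoic pivalic anhydride F4, which acylates lithiated (S)-4-benzyl-1,3-oxazolidin-2-one to give (4S)-4-benzyl-3-[4-(Dec)butanoyl]-1,3-oxazolidin-2-one F5. NaHMDS in THF at −78 °C forms the chelated Z-enolate, sodium (Z)-1-[(4S)-4-benzyl-2-oxo-1,3-oxazolidin-3-yl]-4-(Dec)but-1-en-1-olate F6. Allyl bromide should alkylate F6 on the face away from the benzyl group (Evans alkylation) to give (4S)-4-benzyl-3-[(2R)-2-[2-(Dec)ethyl]pent-4-enoyl]-1,3-oxazolidin-2-one F7. LiBH4 in wet Et2O removes the auxiliary and the sequence comes back to the route at 21.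

2. Step 3. What may go wrong: poor or reversed facial selectivity in the quaternisation, if attack trans to the C8 methyl (as in conformationally mobile 2,3-dialkylcyclohexanone enolates) competes with axial attack on the locked enolate; competing deprotonation at C5 is a second concern. Fallback (inverted order of the two C–C bond formations, which places the two C9 substituents the other way round for the same facial preference): setting out from 4, the enolate 5 is allylated first (allyl bromide, −78 °C) to give (2R,3S,6R)-6-[4-(1,3-dioxolan-2-yl)-2-methylbutan-2-yl]-3-methyl-2-(prop-2-en-1-yl)cyclohexan-1-one F8. LDA converts F8 into lithium (3S,6R)-6-[4-(1,3-dioxolan-2-yl)-2-methylbutan-2-yl]-3-methyl-2-(prop-2-en-1-yl)cyclohex-1-en-1-olate F9, which is methylated with iodomethane, and the sequence comes back to the route at 8.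

3. Step 5. What may go wrong: slow C–C coupling at the doubly α-branched ketone, so that simple reduction of the aldehyde, intermolecular coupling, or titanium-mediated enolisation with loss of the C5 configuration takes over. Fallback (pinacol coupling and a separate deoxygenation in place of the one-pot titanium process): setting out from 9, SmI2 in THF/t-BuOH closes ring A by ketyl–carbonyl coupling to the cis-diol (4aR,7S,8S)-4,4,7,8-tetramethyl-8-(prop-2-en-1-yl)decahydronaphthalene-1,8a-diol F10. Thiocarbonyldiimidazole/DMAP in hot toluene converts F10 into its cyclic thionocarbonate, the 1,3-dioxolane-2-thione fused across C1 and C10 F11, and heating with P(OMe)3 (Corey–Winter elimination) gives the C1=C10 alkene, coming back to the route at 10.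

**Further compounds**

F1 | step 11 | 9-[4-(Dec)butyl]-9-borabicyclo[3.3.1]nonane | C[C@H]1CC[C@H]2C(=CCCC2(C)C)[C@@]1(C)CCCCB1C2CCCC1CCC2
F2 | step 11 | 4-(Dec)butan-1-ol | C[C@H]1CC[C@H]2C(=CCCC2(C)C)[C@@]1(C)CCCCO
F3 | step 11 | 4-(Dec)butanoic acid | C[C@H]1CC[C@H]2C(=CCCC2(C)C)[C@@]1(C)CCCC(=O)O
F4 | step 11 | 4-(Dec)butanoic pivalic anhydride | C[C@H]1CC[C@H]2C(=CCCC2(C)C)[C@@]1(C)CCCC(=O)OC(=O)C(C)(C)C
F5 | step 11 | (4S)-4-benzyl-3-[4-(Dec)butanoyl]-1,3-oxazolidin-2-one | C[C@H]1CC[C@H]2C(=CCCC2(C)C)[C@@]1(C)CCCC(=O)N1C(=O)OC[C@@H]1Cc1ccccc1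
F6 | step 11 | sodium (Z)-1-[(4S)-4-benzyl-2-oxo-1,3-oxazolidin-3-yl]-4-(Dec)but-1-en-1-olate | C[C@H]1CC[C@H]2C(=CCCC2(C)C)[C@@]1(C)CC/C=C(\O[Na])N1C(=O)OC[C@@H]1Cc1ccccc1
F7 | step 11 | (4S)-4-benzyl-3-[(2R)-2-[2-(Dec)ethyl]pent-4-enoyl]-1,3-oxazolidin-2-one | C[C@H]1CC[C@H]2C(=CCCC2(C)C)[C@@]1(C)CC[C@H](CC=C)C(=O)N1C(=O)OC[C@@H]1Cc1ccccc1
F8 | step 3 | (2R,3S,6R)-6-[4-(1,3-dioxolan-2-yl)-2-methylbutan-2-yl]-3-methyl-2-(prop-2-en-1-yl)cyclohexan-1-one | C[C@H]1CC[C@H](C(C)(C)CCC2OCCO2)C(=O)[C@@H]1CC=C
F9 | step 3 | lithium (3S,6R)-6-[4-(1,3-dioxolan-2-yl)-2-methylbutan-2-yl]-3-methyl-2-(prop-2-en-1-yl)cyclohex-1-en-1-olate | C[C@H]1CC[C@H](C(C)(C)CCC2OCCO2)C(O[Li])=C1CC=C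
F10 | step 5 | (4aR,7S,8S)-4,4,7,8-tetramethyl-8-(prop-2-en-1-yl)decahydronaphthalene-1,8a-diol (cis-diol, C1/C8a configuration not assigned) | C[C@H]1CC[C@H]2C(O)(C(O)CCC2(C)C)[C@@]1(C)CC=C
F11 | step 5 | cyclic thionocarbonate of F10 (1,3-dioxolane-2-thione fused across C1 and C10) | C[C@H]1CC[C@H]2C3(OC(=S)OC3CCC2(C)C)[C@@]1(C)CC=C
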